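**Retrosynthetic overview**
1. Target ⇐ fluoride removal of the C7 silyl ether, then hydrogenolysis of three phenolic benzyl ethers.
2. The THF ring (the only ring of the target, formed last) ⇐ acid-mediated 5-exo etherification of an acyclic triol: C9–OH traps the C7' benzylic cation, setting C7' trans to the CH2OH.
3. Triol ⇐ LiAlH4 opening of a trans-α-(hydroxybenzyl)-β-substituted γ-butyrolactone ⇐ late aldol of the lactone enolate 17 with 3,4-bis(benzyloxy)benzaldehyde 8 (C7'–C8' bond, sets C8').
4. Lactone 17 (a temporary ring, formed first) ⇐ Evans Mg-catalysed anti-aldol of a succinate imide 14 with O-benzylvanillin 5 (C7–C8 bond, sets C7 and C8), then reductive auxiliary removal and lactonisation.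
5. Both aldehydes come from catechol, the C4 unit from succinic anhydride, and the auxiliary from D-valine.

Assumption: the target is read as (2S,3R,4R) on the THF with an (R) carbinol. The C7' carbinol epimers from step 15 are carried as a mixture because that centre is re-set in step 17.

Lignan numbering used below: C7 = guaiacyl carbinol, C8 = THF C4, C9 = THF C5, C8' = THF C3, C9' = CH2OH, C7' = THF C2.

**Branch A: guaiacyl aldehyde**

Step 1
Reactants: 1 catechol
Product: 2 guaiacol (2-methoxyphenol)
Conditions: MeI (1.0 equiv), K2CO3 (1.0 equiv), acetone, reflux; separate from veratrole and recovered catechol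
Reagents that add atoms: iodomethane, CI
Why: Williamson mono-O-methylation; statistical, but the neutral diether and the diol are easily removed by extraction and distillation.

Step 2
Reactants: 2 guaiacol
Product: 3 4-bromo-2-methoxyphenol
Conditions: NBS, MeCN, 0 °C → rt
Reagents that add atoms: N-bromosuccinimide, O=C1CCC(=O)N1Br
Why: electrophilic aromatic bromination para to the free OH, the strongest director.

Step 3
Reactants: 3 4-bromo-2-methoxyphenol
Product: 4 1-(benzyloxy)-4-bromo-2-methoxybenzene
Conditions: BnBr, K2CO3, DMF, rt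
Reagents that add atoms: benzyl bromide, BrCc1ccccc1
Why: Williamson etherification of the phenol.

Step 4
Reactants: 4 1-(benzyloxy)-4-bromo-2-methoxybenzene
Product: 5 4-(benzyloxy)-3-methoxybenzaldehyde
Conditions: n-BuLi, THF, −78 °C; DMF; aq NH4Cl
Reagents that add atoms: N,N-dimethylformamide, CN(C)C=O
Why: Br–Li exchange followed by Bouveault formylation; exchange is much faster than benzylic deprotonation at −78 °C.

**Branch B: catechol aldehyde**

Step 5
Reactants: 1 catechol
Product: 6 1,2-bis(benzyloxy)benzene
Conditions: BnBr (2.2 equiv), K2CO3, DMF, 60 °C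
Reagents that add atoms: benzyl bromide, BrCc1ccccc1
Why: double Williamson etherification.

Step 6
Reactants: 6 1,2-bis(benzyloxy)benzene
Product: 7 4-bromo-1,2-bis(benzyloxy)benzene
Conditions: NBS, MeCN, rt
Reagents that add atoms: N-bromosuccinimide, O=C1CCC(=O)N1Br
Why: para-selective electrophilic bromination of a dialkoxybenzene; both para positions are equivalent.

Step 7
Reactants: 7 4-bromo-1,2-bis(benzyloxy)benzene
Product: 8 3,4-bis(benzyloxy)benzaldehyde
Conditions: n-BuLi, THF, −78 °C; DMF; aq NH4Cl
Reagents that add atoms: N,N-dimethylformamide, CN(C)C=O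
Why: Br–Li exchange and Bouveault formylation.

**Branch C: chiral acyl donor**

Step 8
Reactants: 9 D-valine
Product: 10 D-valinol, (R)-2-amino-3-methylbutan-1-ol
Conditions: NaBH4, I2, THF, reflux; MeOH, then aq KOH
Reagents that add atoms: none
Why: in situ borane reduction of the amino acid; the stereocentre is untouched.

Step 9
Reactants: 10 D-valinol
Product: 11 (R)-4-isopropyloxazolidin-2-one
Conditions: (EtO)2CO, K2CO3 (cat.), 130 °C, distil off EtOH
Reagents that add atoms: diethyl carbonate, CCOC(=O)OCC
Why: carbonylative cyclisation of the 1,2-amino alcohol.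

Step 10
Reactants: 12 succinic anhydride
Product: 13 monomethyl succinate (4-methoxy-4-oxobutanoic acid)
Conditions: MeOH, reflux
Reagents that add atoms: methanol, CO
Why: anhydride methanolysis stops cleanly at the half ester.

Step 11
Reactants: 13 monomethyl succinate; 11 (R)-4-isopropyloxazolidin-2-one
Product: 14 methyl 4-[(R)-4-isopropyl-2-oxooxazolidin-3-yl]-4-oxobutanoate
Conditions: PivCl, Et3N, THF, −20 °C; then 11, LiCl, rt
Reagents that add atoms: none
Why: N-acylation through the mixed pivalic anhydride; the oxazolidinone attacks the unhindered carbonyl.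

**Main line**

Step 12
Reactants: 14 succinate imide; 5 4-(benzyloxy)-3-methoxybenzaldehyde
Product: 15 methyl (3S,4R)-4-[4-(benzyloxy)-3-methoxyphenyl]-4-hydroxy-3-{[(4R)-4-isopropyl-2-oxooxazolidin-3-yl]carbonyl}butanoate
Conditions: MgCl2 (0.2 equiv), Et3N (2 equiv), TMSCl (1.5 equiv), EtOAc, rt, 24 h; then TFA (cat.), MeOH, 0 °C, 15 min, immediate workup
Reagents that add atoms: none (the TMS ether is cleaved in the workup)
Why: Evans Mg-catalysed anti-aldol. The chelated (Z)-magnesium enolate of the imide adds to the aryl aldehyde through a boat transition state on the face away from the isopropyl group, and the (R)-auxiliary gives the (3S,4R) anti adduct, setting C8 and C7 (7R).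

Step 13
Reactants: 15 anti-aldol adduct
Product: 16 methyl (3S,4R)-4-[4-(benzyloxy)-3-methoxyphenyl]-4-[(tert-butyldimethylsilyl)oxy]-3-{[(4R)-4-isopropyl-2-oxooxazolidin-3-yl]carbonyl}butanoate
Conditions: TBSOTf, 2,6-lutidine, CH2Cl2, −78 → 0 °C
Reagents that add atoms: tert-butyldimethylsilyl triflate, CC(C)(C)[Si](C)(C)OS(=O)(=O)C(F)(F)F
Why: silylation of the hindered benzylic alcohol blocks γ-lactonisation through O7 and later ionisation or participation of O7.

Step 14
Reactants: 16 silyl ether imide
Product: 17 (R)-4-{(R)-[4-(benzyloxy)-3-methoxyphenyl][(tert-butyldimethylsilyl)oxy]methyl}dihydrofuran-2(3H)-one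
Conditions: LiBH4 (1.1 equiv), MeOH (1.1 equiv), THF, 0 °C; aq NH4Cl; then PPTS (cat.), CH2Cl2, rt; auxiliary 11 recovered
Reagents that add atoms: none
Why: the imide carbonyl is reduced chemoselectively over the methyl ester (reductive auxiliary cleavage). The new primary alcohol (C9–OH) then lactonises 5-exo onto the ester; C8 is not epimerisable in the product.

Step 15 (late fragment coupling)
Reactants: 17 lactone; 8 3,4-bis(benzyloxy)benzaldehyde
Product: 18 (3S,4R)-3-{[3,4-bis(benzyloxy)phenyl](hydroxy)methyl}-4-{(R)-[4-(benzyloxy)-3-methoxyphenyl][(tert-butyldimethylsilyl)oxy]methyl}dihydrofuran-2(3H)-one, as a mixture of carbinol (C7') epimers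
Conditions: LDA (1.1 equiv), THF, −78 °C, 30 min; then 8, −78 °C; AcOH quench at −78 °C
Reagents that add atoms: none
Why: lithium lactone-enolate aldol. The aldehyde approaches anti to the bulky β-substituent, giving the 3,4-trans lactone and so setting C8'; the uncontrolled carbinol centre is irrelevant because it is ionised in step 17.

Step 16
Reactants: 18 aldol lactone
Product: 19 (2R,3R)-2-{[3,4-bis(benzyloxy)phenyl](hydroxy)methyl}-3-{(R)-[4-(benzyloxy)-3-methoxyphenyl][(tert-butyldimethylsilyl)oxy]methyl}butane-1,4-diol (C7' epimers)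
Conditions: LiAlH4, THF, −20 → 0 °C; Rochelle salt workup
Reagents that add atoms: none
Why: hydride reduction of the lactone to the 1,4-diol; benzyl and TBS ethers are inert, and the low temperature suppresses retro-aldol.

Step 17
Reactants: 19 triol
Product: 20 [(2S,3R,4R)-2-[3,4-bis(benzyloxy)phenyl]-4-{(R)-[4-(benzyloxy)-3-methoxyphenyl][(tert-butyldimethylsilyl)oxy]methyl}tetrahydrofuran-3-yl]methanol
Conditions: CSA (10 mol %), CH2Cl2, 0 °C → rt, short reaction time, Et3N quench
Reagents that add atoms: none (loss of H2O)
Why: SN1 cycloetherification. The free C7' alcohol ionises to a p-alkoxybenzyl cation that is captured 5-exo by C9–OH (capture by C9'–OH would give an oxetane). Reversible ionisation delivers the 2,3-trans aryl (7'S) from both epimers, and the silylated C7 oxygen does not ionise under these conditions.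

Step 18
Reactants: 20 silyl ether
Product: 21 (R)-[4-(benzyloxy)-3-methoxyphenyl][(3R,4R,5S)-5-[3,4-bis(benzyloxy)phenyl]-4-(hydroxymethyl)tetrahydrofuran-3-yl]methanol
Conditions: TBAF, THF, 0 °C → rt
Reagents that add atoms: none
Why: fluoride desilylation under non-acidic conditions, so the free benzylic alcohol cannot ionise and close to a furofuran.

Step 19
Reactants: 21 tribenzyl ether
Product: 22 (2S,3R,4R)-2-(3,4-dihydroxyphenyl)-3-(hydroxymethyl)-4-[(R)-hydroxy(4-hydroxy-3-methoxyphenyl)methyl]tetrahydrofuran
Conditions: H2 (1 atm), 10% Pd/C, EtOAc, rt, monitored and stopped at complete O-debenzylation (about 1 h); filter, no acid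
Reagents that add atoms: none
Why: hydrogenolysis of aryl benzyl ethers is much faster under neutral conditions than cleavage of the benzylic alcohol or the 2-aryl-THF C–O bond.

**Compound list**

1 | catechol | Oc1ccccc1O | starting material
2 | guaiacol | COc1ccccc1O | intermediate
3 | 4-bromo-2-methoxyphenol | COc1cc(Br)ccc1O | intermediate
4 | 1-(benzyloxy)-4-bromo-2-methoxybenzene | COc1cc(Br)ccc1OCc1ccccc1 | intermediate
5 | 4-(benzyloxy)-3-methoxybenzaldehyde | COc1cc(C=O)ccc1OCc1ccccc1 | intermediate
6 | 1,2-bis(benzyloxy)benzene | c1ccc(COc2ccccc2OCc2ccccc2)cc1 | intermediate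
7 | 4-bromo-1,2-bis(benzyloxy)benzene | Brc1ccc(OCc2ccccc2)c(OCc2ccccc2)c1 | intermediate
8 | 3,4-bis(benzyloxy)benzaldehyde | O=Cc1ccc(OCc2ccccc2)c(OCc2ccccc2)c1 | intermediate
9 | D-valine | CC(C)[C@@H](N)C(=O)O | starting material
10 | D-valinol | CC(C)[C@@H](N)CO | intermediate
11 | (R)-4-isopropyloxazolidin-2-one | CC(C)[C@@H]1COC(=O)N1 | intermediate (auxiliary, recovered in step 14)
12 | succinic anhydride | O=C1CCC(=O)O1 | starting material
13 | monomethyl succinate | COC(=O)CCC(=O)O | intermediate
14 | methyl 4-[(R)-4-isopropyl-2-oxooxazolidin-3-yl]-4-oxobutanoate | COC(=O)CCC(=O)N1[C@H](C(C)C)COC1=O | intermediate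
15 | (3S,4R) anti-aldol imide | COc1cc([C@H](O)[C@H](CC(=O)OC)C(=O)N2[C@H](C(C)C)COC2=O)ccc1OCc1ccccc1 | intermediate
16 | (3S,4R) TBS ether imide | COc1cc([C@H](O[Si](C)(C)C(C)(C)C)[C@H](CC(=O)OC)C(=O)N2[C@H](C(C)C)COC2=O)ccc1OCc1ccccc1 | intermediate
17 | (R)-4-[(R)-aryl(TBSO)methyl]butyrolactone | COc1cc([C@H](O[Si](C)(C)C(C)(C)C)[C@H]2COC(=O)C2)ccc1OCc1ccccc1 | intermediate
18 | (3S,4R) trans aldol lactone, C7' epimers | COc1cc([C@H](O[Si](C)(C)C(C)(C)C)[C@H]2COC(=O)[C@@H]2C(O)c2ccc(OCc3ccccc3)c(OCc3ccccc3)c2)ccc1OCc1ccccc1 | intermediate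
19 | (2R,3R) triol, C7' epimers | COc1cc([C@H](O[Si](C)(C)C(C)(C)C)[C@@H](CO)[C@H](CO)C(O)c2ccc(OCc3ccccc3)c(OCc3ccccc3)c2)ccc1OCc1ccccc1 | intermediate
20 | (2S,3R,4R) THF, C7 TBS ether, tribenzyl | COc1cc([C@H](O[Si](C)(C)C(C)(C)C)[C@H]2CO[C@H](c3ccc(OCc4ccccc4)c(OCc4ccccc4)c3)[C@H]2CO)ccc1OCc1ccccc1 | intermediate
21 | tri-O-benzyl derivative of the target | COc1cc([C@H](O)[C@H]2CO[C@H](c3ccc(OCc4ccccc4)c(OCc4ccccc4)c3)[C@H]2CO)ccc1OCc1ccccc1 | intermediate
22 | (2S,3R,4R)-2-(3,4-dihydroxyphenyl)-3-(hydroxymethyl)-4-[(R)-hydroxy(4-hydroxy-3-methoxyphenyl)methyl]tetrahydrofuran | COc1cc([C@H](O)[C@H]2CO[C@H](c3ccc(O)c(O)c3)[C@H]2CO)ccc1O | target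

**Totals**

Total steps: 19.
Longest linear sequence: 12 (steps 1–4, then 12–19).

**Three steps most likely to fail**

- **Step 12 (Mg anti-aldol).** The succinate imide, the valine-derived auxiliary and an electron-rich aldehyde are all untested variations on the Mg anti-aldol precedent. The freed γ-hydroxy ester may also lactonise before silylation. Fallback: make the anti C7/C8 pair without an auxiliary. Homologate 5 to the β-keto ester, reduce it by Noyori asymmetric hydrogenation, then carry out a Fráter–Seebach dianion allylation (anti). TBS protection, ester reduction and oxidative cleavage of the allyl group then give lactone 17.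
- **Step 17 (acid cycloetherification).** The C7' cation can instead undergo Friedel–Crafts closure onto the guaiacyl ring (aryltetralin). The C7 silyl ether may also be lost, leading to a furofuran. Fallback: alkylate the enolate of 17 with 3,4-bis(benzyloxy)benzyl bromide instead of the aldol, reduce to the diol, and close the THF by DDQ-mediated oxidative benzylic C–H etherification.
- **Step 19 (hydrogenolysis).** The benzylic C7–OH or the 2-aryl-THF C–O bond may be cleaved along with the benzyl ethers. Fallback: carry all three phenols as silyl ethers (TBS or TIPS) from steps 3 and 5 onward and finish with a single buffered fluoride deprotection (TBAF/AcOH), with no hydrogenation.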